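The data are simulated for substances that don't exist; noise was put on by code.

- The trap in the two earlier runs was that amber and ochre changed free enzyme and temperature together, so a decay rate divided by free enzyme could look like a constant although the readings could not show that it was one.

| flask | substrate | free enzyme | temperature | remark | time |
|---|---|---|---|---|---|
| amber | 0.035 M | 0.16 µM | 5 °C | run made earlier |  |
| ochre | 0.035 M | 0.24 µM | 30 °C | run made earlier |  |
| alpha | 0.035 M | 0.32 µM | 50 °C |  | 40 h |
| eta | 0.035 M | 0.32 µM |  | at 10 °C until 12 h, from then on at 50 °C | 40 h |
| beta | 0.035 M | 0.32 µM | 10 °C |  | 40 h |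
| zeta | 0.035 M | 0.32 µM | 30 °C |  | 40 h |

| run | time / h | target / % | over-reaction product / % |
|---|---|---|---|
| amber | 20.0 | 89.5 | 10.0 |
| amber | 60.0 | 72.5 | 27.9 |
| amber | 120 | 52.2 | 47.6 |
| amber | 144 | 45.6 | 53.8 |
| amber | 240 | 27.4 | 72.8 |
| ochre | 15.0 | 14.0 | 85.6 |
| ochre | 25.0 | 3.8 | 95.8 |
| ochre | 40.0 | 0.3 | 99.4 |
| ochre | 60.0 | 0 | 99.9 |
| ochre | 72.0 | 0.3 | 100.3 |

(readings scatter by 0.3 percentage points)

- which flask leads in share of target in all that became target or over-reaction product ("all alike" within 1.5 percentage points) (alpha / eta / beta / zeta / all alike)
- share of target in all that became target or over-reaction product, alpha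
- share of target in all that became target or over-reaction product, eta
- share of target in all that became target or over-reaction product, beta
- share of target in all that became target or over-reaction product, zeta



- I solved the cold end first: target in amber fell at 0.00538 /h, and this line carried back from the first reading to the start gave 99.7%, nearly all of the charge, so I treated the making of target as over early and the rest as one first-order decay.

- At the warm end, ochre's first two readings gave 0.130 /h, and I judged, since the runs could not show it, that this decay took no free enzyme.

- The two constants gave an activation energy of 89.4 kJ/mol and, at 10 °C, a rate constant of 0.0106 /h, hence 65.1 h; this half-life of target at the flask's temperature was what I carried: in a flask held at one temperature, once making is over, the share of target (the selectivity) is one half raised to the elapsed time over that half-life.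

- Amber and beta look nearly alike, yet amber's half-life of 129 h was twice beta's, so at 40 h I reckoned 80.6% for amber but 65.3% for beta, giving the larger charge of free enzyme in beta no part in my reckoning.

- Zeta shares ochre's temperature, so I gave it 0.543%, beside ochre's reading of 0.3% at that time; at 50 °C the half-life came to 0.592 h, which makes 67.6 half-lives in alpha and 47.3 in eta after its change, so I expected beta to lead and alpha and eta to hold no target.

- The forecast, made “assuming rate scales with enzyme”, named beta at 45.8%, lower than my figure, with 0.1% for zeta, 0% for alpha and 0% for eta.

- The flasks gave beta as leader at 65.1%, then zeta at 0.554%, alpha at 0% and eta at 0%.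

    free enzyme → unfolded enzyme (k = 0.0400 /h, Ea = 214 kJ/mol)
    substrate + free enzyme → target + free enzyme, rate k2*[substrate]*[free enzyme]/(1 + ([substrate]/Km2) + ([target]/Kp2)) (18.0 mM, 0.0540 M, k = 68000 /M/s, Ea = 30.0 kJ/mol)
    target → over-reaction product (k = 0.130 /h, Ea = 89.0 kJ/mol)
    2 substrate → homo dimer (k = 0.750 /M/h, Ea = 83.0 kJ/mol)
    (constants at 30 °C)

- In eta, half of the turnover from substrate to target up to the asked time was done by 0.0531 h, far sooner than the 65 h that target's half-life by its step to over-reaction product measured at 0.0531 h, a figure that stood beside my 65.1 h. Over the 40 h of beta my half-life left 65.3% against the 65.1% found, and over the 12 h of eta's cold stage it left 88.0%, while eta held 88.0% of target at 12.0 h.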